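## Structural features

The target, (S)-salazinic acid (C18H12O10), is a depsidone: two benzene rings, ring A and ring B, are joined through a diaryl ether oxygen and through an aryl ester, and these two links close the seven-membered lactone ring C. Ring B is also fused to a five-membered hydroxy lactone, ring D (a 3-hydroxyphthalide). Lower-case locants are used for the ring carbons: a1 to a6 of ring A carry, in order, the carbonyl of ring C, the ether oxygen, a formyl group, a hydroxyl, hydrogen and a methyl group; b1 to b6 of ring B carry the ester oxygen of ring C, a hydroxymethyl group, a hydroxyl, the carbonyl of ring D, the lactol carbon and the ether oxygen. The only stereocentre is the lactol carbon on b5, of (S) configuration; it has no stereogenic neighbour and, as the hemiacetal of a 2-formylbenzoic acid, it can invert through the open formyl acid. Fragile groups are the aryl ester of ring C (opened by hydroxide or alkoxide), the o-hydroxybenzyl alcohol at b2 (quinone methide formation, hydrogenolysis, oxidation), the lactol, and the salicylaldehyde unit of ring A. The real difficulty is ring B, with six different substituents in a fixed order, and the ether oxygen, which is flanked by two ortho substituents on each ring and is therefore a poor candidate for Ullmann or SNAr coupling. The key step uses the fact that b4, b3 and b2 have the carbon pattern of an acetoacetate (ester-bearing carbon, ketone, methyl), while b5, b6 and b1 match the β-carbon, the aryloxy-bearing α-carbon and the ester carbon of a 3-alkoxyacrylate; ring B can therefore be grown on the ether oxygen by forming b4–b5 and b1–b2.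

## Logic of the disconnections

**19 from 18.** No skeletal bond is cut. The lactol carbon equilibrates in solution, so an asymmetric bond construction would gain nothing; the configuration is fixed only in the crystal and is set last, by seeded crystallization of the racemate. The demand is that 18 racemizes in the slurry and crystallizes as a conglomerate.

**18 from 16.** The acyl C–O bond of ring D (b4 carbonyl to ring oxygen) is cut, together with the O–Si bond of the b2 side chain and the two C–OMe bonds of an acetal on b5. A hydroxyphthalide is the closed form of a 2-formylbenzoate, so ring D and the stereocentre reduce to a methyl ester beside a masked aldehyde. All acid-labile masks then fall in one aqueous acid step. The demand is that the ester is cleaved by the neighbouring formyl group and not by hydroxide, which would open ring C.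

**16 from 14.** The bond from a3 to the formyl carbon is cut. a3 is ortho to a free hydroxyl at a4, so a phenoxide-directed formylation can make this bond; ring A becomes a plain orsellinate unit. The demand is that the formylation chooses a3 over a5 and spares the lactone, acetal and silyl ether.

**14 from 13, and 13 from 12.** The ester bond of ring C (carbonyl on a1 to oxygen on b1) is cut, then two O–benzyl bonds. The ether bridge holds the acid and the b1 hydroxyl side by side, so the seven-membered lactone closes from the hydroxy acid. A tert-butyl ester would be the most inert ester during ring construction, but its removal needs acid, which the acetal and the silyl ether would not survive. A benzyl ester shielded by two ortho substituents is chosen, and a benzyl ether at a4 in place of an acetal-type ether, so that one neutral hydrogenolysis frees both the acid for the lactone and the phenol for the formylation.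

**12 from 11, and 11 from 10.** The O–Si bond and then the b2–CH2OH bond are cut. b2 is the only unsubstituted carbon of a resorcinol and lies between its two hydroxyls, so formaldehyde can be introduced there and nowhere else on ring B. The demands are that ring A carries no free phenol at this stage (hence the a4 ether) and that the primary alcohol can be silylated in the presence of two hindered phenols.

**10 from 6 and 7 (key disconnection).** The bonds b4–b5 and b1–b2 are cut. Ring B disappears and leaves 7 and an acyclic 2-aryloxy-3-methoxyacrylate. Five of the six substituents of ring B are placed by the connectivity of two three-carbon pieces, and the hindered diaryl ether is reduced to an ether between ring A and a non-aromatic carbon. The demands are that a tetrasubstituted, donor-substituted alkene accepts a stabilized carbanion, that the methyl ketone and not the ring A ester completes the ring, and that the ring A ester survives methoxide.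

**6 from 5, and 5 from 2 and 4.** The O–CH3 bond of the enol ether is cut, then the bond between the a2 oxygen and the α-carbon. The second cut corresponds to carbenoid insertion into the phenolic O–H bond, which forms a crowded C–O bond under neutral conditions. The demands are O- over C-methylation and insertion into a hydrogen-bonded phenol.

**4 from 3, and 2 from 1.** Diazo transfer to a commercial keto ester, and a double benzylation that leaves the chelated ortho hydroxyl of 1 free.

## Other disconnections considered

**Alternative 1:** The cut is in ring D, between the ring oxygen and the lactol carbon; the lactol is traced back to an isocoumarin, A1, in which two enol carbons bridge the b4 carboxyl and b5.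
- Forward key step: ozone would add to the enol ester alkene of A1. Fragmentation and reductive work-up would leave an aldehyde on b5 and a mixed anhydride of the b4 acid with a one-carbon acid. That fragment is lost on work-up and the freed acid adds to the aldehyde to give the protected lactol A2.
- In its favour: ring D appears at the right oxidation level under non-basic conditions that ring C tolerates, no ester has to be hydrolysed, and an isocoumarin is a sturdier mask than an acetal.
- Against it here: ozone would have to select the alkene in the presence of two oxygenated arenes, an aldehyde, the acetal-type C–H bonds of methoxymethyl ethers and a benzylic silyl ether. More seriously, A1 still contains the hexasubstituted ring B and the hindered ether, now with an extra fused ring, so the hard part is untouched and two carbons are installed only to be excised.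
- Comparison: on stereochemistry the plans are equal, since the lactol forms as an equilibrating pair either way and both need the same final crystallization. On unmasking ring D the alternative is the better, being neutral and independent of neighbouring-group ester cleavage. On structure and step economy the chosen plan is ahead, because its ring D precursors (ester and acetal) arrive with the building blocks of the ring-forming step.

**Alternative 2:** Three bonds of ring A are cut (a1–a2, a3–a4, a5–a6). This leads to triyne A3: a fully substituted ring B carrying a but-2-ynoate on the b1 oxygen and, on the b6 oxygen, an alkynyl ether whose propargylic oxygen is tied through a dimethylsilyl group to an ethynyl unit.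
- Forward key step: RhCl(PPh3)3 (monovalent rhodium) would couple two alkynes oxidatively to a rhodacyclopentadiene, insert the third and eliminate reductively to A4, closing ring A, ring C and an oxasilole at once. Oxidative cleavage of the aryl–silicon bond would then supply the a4 hydroxyl and the a3 hydroxymethyl group, the latter to be oxidized to the aldehyde.
- In its favour: three C–C bonds and two rings in one step, with the a3 carbon and the a4 oxygen placed by the tether and no regiochemical question.
- Against it here: an aryl alkynyl ether and an aryl alkynoate are very labile functions to ask of a hexasubstituted arene. Ring B with two differentiated oxygen atoms must be made beforehand. The seven-membered ring requires the disfavoured s-cis ester conformer. The silicon-to-oxygen oxidation needs peroxide with fluoride or base, which threatens ring C.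
- Comparison: on the regiochemistry of the a3 formyl group the alternative is the better, since the chosen plan relies on a late ortho-formylation (step 10). On closing ring C it is equal or better, as no separate lactonization is needed. It spends its strongest step on ring A, which the chosen plan takes ready-made from 1, and leaves ring B to a separate and longer synthesis, so on overall step economy and mechanistic risk the chosen plan is preferred.

**Alternative 3:** The ester bond of ring C and the a5–a6 bond of ring A are cut. Ring A then derives from dehydroacetic acid A5, used as its 4-aryloxy derivative A6, in which ring B is attached through the b6 oxygen and carries a free b1 hydroxyl.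
- Forward key step: Cs2CO3 would generate the b1 phenoxide, which attacks the pyranone carbonyl (acyl transfer, closing ring C). The ring-opened methyl ketone then condenses with the acetyl group (aldol, dehydration, enolization) to aromatize ring A and give A7.
- In its favour: all carbons of ring A come from a commodity chemical, the ether bond is made by addition–elimination on a pyranone and not on an arene, and A7 is reached without hydrogenolysis or a separate lactonization.
- Against it here: as in alternative 2, ring B must be supplied fully substituted, now as an unsymmetrical catechol whose two hydroxyls must be told apart. The aldol can close in two ways, both six-membered; the acetyl methyl attacking the liberated ketone would place the methyl group para to the ester carbonyl. The new aryl ester must survive the carbonate that forms it.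
- Comparison: forming the hindered ether before the ring is aromatic is common to both plans, so they are equal there. A7 is the protected counterpart of 14 and faces the same a3 versus a5 question in the formylation, again equal. From diaryl ether to depsidone the alternative is shorter and so the better. Overall the chosen plan is preferred because its ring-forming step creates the hexasubstituted ring, whereas the alternative consumes it.

Key step: step 5

Assumption: in solution the lactol carbon of 18 and 19 equilibrates through the open formyl acid, so the (S) configuration is that of the crystalline product; step 12 presupposes that 18 crystallizes as a conglomerate and that (S) seed crystals are at hand (for example from a small sample resolved on a chiral stationary phase).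

## Route

Step 1
Reactants: 1 orsellinic acid (2,4-dihydroxy-6-methylbenzoic acid)
Product: 2 benzyl 4-(benzyloxy)-2-hydroxy-6-methylbenzoate
Conditions: BnBr (2.1 equiv), K2CO3 (2.2 equiv), DMF, 0 °C to rt
Reagents that add atoms: benzyl bromide, BrCc1ccccc1
Why: Williamson alkylation under mild carbonate conditions: the carboxylate and the more acidic, unhindered para hydroxyl are benzylated, whereas the ortho hydroxyl is held in a hydrogen bond to the ester carbonyl and stays free for step 3; the temperature is kept low because 1 decarboxylates on heating.

Step 2
Reactants: 3 methyl 4,4-dimethoxy-3-oxobutanoate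
Product: 4 methyl 2-diazo-4,4-dimethoxy-3-oxobutanoate
Conditions: p-ABSA (1.1 equiv), Et3N, MeCN, 0 °C to rt
Reagents that add atoms: 4-acetamidobenzenesulfonyl azide (p-ABSA), CC(=O)Nc1ccc(cc1)S(=O)(=O)N=[N+]=[N-]
Why: Regitz diazo transfer from a sulfonyl azide to the active methylene of a β-keto ester; the acetal is inert to the basic conditions and p-ABSA is a comparatively safe transfer reagent.

Step 3
Reactants: 2 benzyl 4-(benzyloxy)-2-hydroxy-6-methylbenzoate; 4 methyl 2-diazo-4,4-dimethoxy-3-oxobutanoate
Product: 5 methyl 2-[5-(benzyloxy)-2-(benzyloxycarbonyl)-3-methylphenoxy]-4,4-dimethoxy-3-oxobutanoate (racemic; keto and enol forms)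
Conditions: Rh2(OAc)4 (2 mol %), slow addition of 4 (1.3 equiv), CH2Cl2, reflux
Reagents that add atoms: none
Why: Rh2(OAc)4 converts the acceptor-substituted diazo compound into an electrophilic rhodium carbenoid that inserts into the phenolic O–H bond (oxonium ylide, then proton shift), a known route to 2-aryloxy-3-oxo esters that forms the crowded C–O bond under neutral conditions; slow addition limits carbene dimerization. The new carbon is racemic and becomes planar in step 4.

Step 4
Reactants: 5 methyl 2-[5-(benzyloxy)-2-(benzyloxycarbonyl)-3-methylphenoxy]-4,4-dimethoxy-3-oxobutanoate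
Product: 6 methyl (Z)-2-[5-(benzyloxy)-2-(benzyloxycarbonyl)-3-methylphenoxy]-3,4,4-trimethoxybut-2-enoate (Z drawn; a mixture of alkene isomers is acceptable)
Conditions: Cs2CO3 (1.2 equiv), Me2SO4 (1.2 equiv), DMF, 0 °C to rt
Reagents that add atoms: dimethyl sulfate, COS(=O)(=O)OC
Why: O-alkylation of the cesium enolate of a β-keto ester by a hard electrophile in a dipolar aprotic solvent; C-methylation would create a quaternary carbon bearing four bulky groups and is disfavoured. The alkene geometry is lost in step 5, so no control is needed.

Step 5
Reactants: 6 methyl (Z)-2-[5-(benzyloxy)-2-(benzyloxycarbonyl)-3-methylphenoxy]-3,4,4-trimethoxybut-2-enoate; 7 methyl acetoacetate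
Product: 10 methyl 3-[5-(benzyloxy)-2-(benzyloxycarbonyl)-3-methylphenoxy]-2-(dimethoxymethyl)-4,6-dihydroxybenzoate, via acyclic addition-elimination adduct 8 (not isolated), via cyclohexenedione tautomer 9 (not isolated)
Conditions: 7 (3 equiv), NaOMe (2.2 equiv), MeOH, rt to 60 °C; then AcOH
Reagents that add atoms: none
Why: The sodium enolate of 7 adds through its doubly activated central carbon to the β-carbon of the push-pull acrylate 6, and loss of methoxide gives adduct 8 (bond b4–b5, conjugate addition–elimination). 8 is deprotonated to a delocalized anion through which the b5=b6 geometry equilibrates, so both isomers of 6 converge. Proton exchange in methanol supplies a small share of the methyl ketone enolate, which attacks the acrylate ester carbonyl in a 6-exo-trig Claisen (Dieckmann-type) closure (bond b1–b2) to give 9; enolization to the resorcinol and phenoxide formation make the sequence irreversible. The closest known reaction type is the Michael–Claisen benzannulation of acetoacetates with crotonates, alkynoates and β-alkoxyacrylates to resorcylates. Regiochemistry follows from acidity: only the central carbon is deprotonated at the start, so it makes the first bond, and the methyl group can then reach only the acrylate ester. O-acylation to a 2-pyranone is reversible under methoxide, whereas C-acylation ends in the aromatic phenoxide. The ring A benzyl ester is flanked by two ortho substituents and excess 7 keeps free methoxide low, so it should neither condense nor exchange; no stereocentre is formed.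

Step 6
Reactants: 10 methyl 3-[5-(benzyloxy)-2-(benzyloxycarbonyl)-3-methylphenoxy]-2-(dimethoxymethyl)-4,6-dihydroxybenzoate
Product: 11 methyl 3-[5-(benzyloxy)-2-(benzyloxycarbonyl)-3-methylphenoxy]-2-(dimethoxymethyl)-4,6-dihydroxy-5-(hydroxymethyl)benzoate
Conditions: 37% aq. CH2O (5 equiv), NaOH (1.1 equiv), THF/H2O, 0 °C; then AcOH
Reagents that add atoms: formaldehyde, C=O
Why: Lederer–Manasse hydroxymethylation: the resorcinol phenoxide attacks formaldehyde at b2, the only unsubstituted ring carbon and ortho to both hydroxyls; ring A carries no free phenol and is inert, and excess formaldehyde at low temperature suppresses diarylmethane formation.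

Step 7
Reactants: 11 methyl 3-[5-(benzyloxy)-2-(benzyloxycarbonyl)-3-methylphenoxy]-2-(dimethoxymethyl)-4,6-dihydroxy-5-(hydroxymethyl)benzoate
Product: 12 methyl 3-[5-(benzyloxy)-2-(benzyloxycarbonyl)-3-methylphenoxy]-5-({[tert-butyl(dimethyl)silyl]oxy}methyl)-2-(dimethoxymethyl)-4,6-dihydroxybenzoate
Conditions: TBSCl (1.05 equiv), imidazole (2 equiv), DMF, -20 to 0 °C
Reagents that add atoms: tert-butyldimethylsilyl chloride, CC(C)(C)[Si](C)(C)Cl
Why: Silylation of the unhindered primary alcohol with one equivalent of reagent at low temperature; the b3 hydroxyl is chelated to the ester and the b1 hydroxyl is flanked on both sides, so both phenols should react more slowly. The silyl ether blocks quinone methide formation and the alcohol oxidation that step 10 would otherwise cause.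

Step 8
Reactants: 12 methyl 3-[5-(benzyloxy)-2-(benzyloxycarbonyl)-3-methylphenoxy]-5-({[tert-butyl(dimethyl)silyl]oxy}methyl)-2-(dimethoxymethyl)-4,6-dihydroxybenzoate
Product: 13 2-[3-({[tert-butyl(dimethyl)silyl]oxy}methyl)-6-(dimethoxymethyl)-2,4-dihydroxy-5-(methoxycarbonyl)phenoxy]-4-hydroxy-6-methylbenzoic acid
Conditions: H2 (1 atm), 10% Pd/C, EtOAc, rt
Reagents that add atoms: none
Why: Hydrogenolysis of the benzyl ester and the aryl benzyl ether over palladium on carbon frees the ring A acid and the a4 phenol in one neutral operation; these two C–O bonds cleave faster than the benzylic silyl ether and acetal, and hydrogen uptake is followed so the reaction stops there.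

Step 9
Reactants: 13 2-[3-({[tert-butyl(dimethyl)silyl]oxy}methyl)-6-(dimethoxymethyl)-2,4-dihydroxy-5-(methoxycarbonyl)phenoxy]-4-hydroxy-6-methylbenzoic acid
Product: 14 methyl 9-({[tert-butyl(dimethyl)silyl]oxy}methyl)-6-(dimethoxymethyl)-3,8-dihydroxy-1-methyl-11-oxo-11H-dibenzo[b,e][1,4]dioxepine-7-carboxylate
Conditions: DCC (1.2 equiv), CH2Cl2 (0.005 M), 0 °C to rt
Reagents that add atoms: none
Why: Carbodiimide lactonization at high dilution: the O-acylisourea of the hindered acid is captured by the b1 hydroxyl held beside it by the ether bridge, the standard closure of the seven-membered depsidone lactone; the a4 hydroxyl (para to the activated acid) and the chelated b3 hydroxyl can react only intermolecularly.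

Step 10
Reactants: 14 methyl 9-({[tert-butyl(dimethyl)silyl]oxy}methyl)-6-(dimethoxymethyl)-3,8-dihydroxy-1-methyl-11-oxo-11H-dibenzo[b,e][1,4]dioxepine-7-carboxylate
Product: 16 methyl 9-({[tert-butyl(dimethyl)silyl]oxy}methyl)-6-(dimethoxymethyl)-4-formyl-3,8-dihydroxy-1-methyl-11-oxo-11H-dibenzo[b,e][1,4]dioxepine-7-carboxylate, via a3-hydroxymethyl phenol 15 (not isolated)
Conditions: MgCl2 (3 equiv), Et3N (6 equiv), (CH2O)n (8 equiv), MeCN, 70 °C; then 10% aq. AcOH
Reagents that add atoms: paraformaldehyde (as formaldehyde), C=O
Why: Magnesium-mediated ortho-formylation of a phenol (Casnati–Skattebøl type): the magnesium phenoxide of a4 adds formaldehyde at an ortho carbon to give 15, which a second formaldehyde oxidizes by hydride transfer; ring B has no free carbon. Of the two ortho sites a3 is expected to be preferred, because the para-acyl phenoxide is quinoid with a2=a3 double-bond character, which makes a3 the nucleophilic end of an aryl enol ether, and because a3 lies between two oxygen atoms, not beside the methyl group.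

Step 11
Reactants: 16 methyl 9-({[tert-butyl(dimethyl)silyl]oxy}methyl)-6-(dimethoxymethyl)-4-formyl-3,8-dihydroxy-1-methyl-11-oxo-11H-dibenzo[b,e][1,4]dioxepine-7-carboxylate
Product: 18 racemic salazinic acid (both configurations at the lactol carbon), via formyl methyl ester 17 (not isolated)
Conditions: TFA/H2O/THF (1:1:4), 40 °C
Reagents that add atoms: water, O
Why: Aqueous acid removes the silyl ether and hydrolyses the dimethyl acetal to 17; the hydrate of the new aldehyde then attacks the neighbouring methyl ester in a 5-exo-trig acyl substitution (neighbouring-group ester cleavage as in 2-formylbenzoates) to give the hydroxyphthalide without hydroxide, so ring C stays closed. The lactol carbon is formed as a racemate.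

Step 12
Reactants: 18 racemic salazinic acid
Product: 19 (S)-salazinic acid
Conditions: slurry in acetone, pyridine (cat.), (S) seed crystals of 19, glass beads, stirring, rt; filtration
Reagents that add atoms: none
Why: Proposed new method: the enantiomers of 18 interconvert in solution through the achiral open formyl acid (ring–chain tautomerism, helped by the trace of pyridine), so if 18 is a conglomerate, grinding a seeded slurry should convert the whole solid into the (S) crystal form by dissolution and regrowth (attrition-enhanced deracemization, Viedma ripening); the configuration is set by the lattice of the seed crystals, and the closest known case is the crystallization-driven deracemization of 3-hydroxyisoindolin-1-ones, which racemize by the same ring opening.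

## Compound list

1 | orsellinic acid (2,4-dihydroxy-6-methylbenzoic acid) | Cc1cc(O)cc(O)c1C(=O)O | starting material
2 | benzyl 4-(benzyloxy)-2-hydroxy-6-methylbenzoate | Cc1cc(OCc2ccccc2)cc(O)c1C(=O)OCc1ccccc1 | intermediate
3 | methyl 4,4-dimethoxy-3-oxobutanoate | COC(=O)CC(=O)C(OC)OC | starting material
4 | methyl 2-diazo-4,4-dimethoxy-3-oxobutanoate | COC(=O)C(=[N+]=[N-])C(=O)C(OC)OC | intermediate
5 | methyl 2-[5-(benzyloxy)-2-(benzyloxycarbonyl)-3-methylphenoxy]-4,4-dimethoxy-3-oxobutanoate (racemic) | COC(=O)C(Oc1cc(OCc2ccccc2)cc(C)c1C(=O)OCc1ccccc1)C(=O)C(OC)OC | intermediate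
6 | methyl (Z)-2-[5-(benzyloxy)-2-(benzyloxycarbonyl)-3-methylphenoxy]-3,4,4-trimethoxybut-2-enoate | COC(=O)/C(Oc1cc(OCc2ccccc2)cc(C)c1C(=O)OCc1ccccc1)=C(/OC)C(OC)OC | intermediate
7 | methyl acetoacetate | COC(=O)CC(C)=O | starting material
8 | dimethyl 2-acetyl-4-[5-(benzyloxy)-2-(benzyloxycarbonyl)-3-methylphenoxy]-3-(dimethoxymethyl)pent-3-enedioate (acyclic adduct, alkene isomers equilibrate) | COC(=O)C(C(C)=O)C(C(OC)OC)=C(Oc1cc(OCc2ccccc2)cc(C)c1C(=O)OCc1ccccc1)C(=O)OC | intermediate (not isolated)
9 | methyl 3-[5-(benzyloxy)-2-(benzyloxycarbonyl)-3-methylphenoxy]-2-(dimethoxymethyl)-4,6-dioxocyclohex-1-ene-1-carboxylate | COC(=O)C1=C(C(OC)OC)C(Oc2cc(OCc3ccccc3)cc(C)c2C(=O)OCc2ccccc2)C(=O)CC1=O | intermediate (not isolated)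
10 | methyl 3-[5-(benzyloxy)-2-(benzyloxycarbonyl)-3-methylphenoxy]-2-(dimethoxymethyl)-4,6-dihydroxybenzoate | COC(=O)c1c(O)cc(O)c(Oc2cc(OCc3ccccc3)cc(C)c2C(=O)OCc2ccccc2)c1C(OC)OC | intermediate
11 | methyl 3-[5-(benzyloxy)-2-(benzyloxycarbonyl)-3-methylphenoxy]-2-(dimethoxymethyl)-4,6-dihydroxy-5-(hydroxymethyl)benzoate | COC(=O)c1c(O)c(CO)c(O)c(Oc2cc(OCc3ccccc3)cc(C)c2C(=O)OCc2ccccc2)c1C(OC)OC | intermediate
12 | methyl 3-[5-(benzyloxy)-2-(benzyloxycarbonyl)-3-methylphenoxy]-5-({[tert-butyl(dimethyl)silyl]oxy}methyl)-2-(dimethoxymethyl)-4,6-dihydroxybenzoate | COC(=O)c1c(O)c(CO[Si](C)(C)C(C)(C)C)c(O)c(Oc2cc(OCc3ccccc3)cc(C)c2C(=O)OCc2ccccc2)c1C(OC)OC | intermediate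
13 | 2-[3-({[tert-butyl(dimethyl)silyl]oxy}methyl)-6-(dimethoxymethyl)-2,4-dihydroxy-5-(methoxycarbonyl)phenoxy]-4-hydroxy-6-methylbenzoic acid | COC(=O)c1c(O)c(CO[Si](C)(C)C(C)(C)C)c(O)c(Oc2cc(O)cc(C)c2C(=O)O)c1C(OC)OC | intermediate
14 | methyl 9-({[tert-butyl(dimethyl)silyl]oxy}methyl)-6-(dimethoxymethyl)-3,8-dihydroxy-1-methyl-11-oxo-11H-dibenzo[b,e][1,4]dioxepine-7-carboxylate | Cc1cc(O)cc2c1C(=O)Oc1c(CO[Si](C)(C)C(C)(C)C)c(O)c(C(=O)OC)c(C(OC)OC)c1O2 | intermediate
15 | methyl 9-({[tert-butyl(dimethyl)silyl]oxy}methyl)-6-(dimethoxymethyl)-3,8-dihydroxy-4-(hydroxymethyl)-1-methyl-11-oxo-11H-dibenzo[b,e][1,4]dioxepine-7-carboxylate | Cc1cc(O)c(CO)c2c1C(=O)Oc1c(CO[Si](C)(C)C(C)(C)C)c(O)c(C(=O)OC)c(C(OC)OC)c1O2 | intermediate (not isolated)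
16 | methyl 9-({[tert-butyl(dimethyl)silyl]oxy}methyl)-6-(dimethoxymethyl)-4-formyl-3,8-dihydroxy-1-methyl-11-oxo-11H-dibenzo[b,e][1,4]dioxepine-7-carboxylate | Cc1cc(O)c(C=O)c2c1C(=O)Oc1c(CO[Si](C)(C)C(C)(C)C)c(O)c(C(=O)OC)c(C(OC)OC)c1O2 | intermediate
17 | methyl 4,6-diformyl-3,8-dihydroxy-9-(hydroxymethyl)-1-methyl-11-oxo-11H-dibenzo[b,e][1,4]dioxepine-7-carboxylate | Cc1cc(O)c(C=O)c2c1C(=O)Oc1c(CO)c(O)c(C(=O)OC)c(C=O)c1O2 | intermediate (not isolated)
18 | racemic salazinic acid (depsidone with 4-formyl, 3,8-dihydroxy, 9-hydroxymethyl and 1-methyl groups, the 6-formyl and 7-carboxyl groups closed to the hydroxyphthalide; both configurations at the lactol carbon) | Cc1cc(O)c(C=O)c2c1C(=O)Oc1c(CO)c(O)c3c(c1O2)C(O)OC3=O | intermediate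
19 | (S)-salazinic acid | Cc1cc(O)c(C=O)c2c1C(=O)Oc1c(CO)c(O)c3c(c1O2)[C@@H](O)OC3=O | target

## Step count and least certain steps

Total step count: 12. Longest linear sequence: 11 steps (steps 1 and 3 to 12, from 1 to 19); step 2 is a one-step side branch.

**Step 12 (Proposed new method).** The solid may crystallize as a racemic compound, so that seeding cannot break the symmetry, or the ring–chain equilibration may be too slow in the slurry for the solid to converge. Fallback, using known techniques: starting from 18, the enantiomers would be separated by preparative chromatography on an immobilized polysaccharide chiral stationary phase with a cold, weakly acidic eluent, under which ring opening is slow. The (S) fraction is crystallized at once from the cold eluate to give 19, and the (R) fraction is re-equilibrated to 18 with a trace of base and recycled. This fallback makes no new compound (entry F0).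

**Step 5 (key step).** Conjugate addition may be slow or fail, since the β-carbon is fully substituted and carries a donor. Methoxide then has time for retro-Claisen loss of the acetyl group from 8 or for exchange of the ring A benzyl ester. On long heating a Smiles-type migration of ring A from the b6 to the b1 oxygen in the phenoxide of 10 cannot be excluded. Fallback: the leaving group at the β-carbon is improved. From 5, NaH and N-phenyltriflimide (THF, 0 °C) would give methyl 2-[5-(benzyloxy)-2-(benzyloxycarbonyl)-3-methylphenoxy]-4,4-dimethoxy-3-(trifluoromethylsulfonyloxy)but-2-enoate F1. Its triflate is displaced by the sodium enolate of 7 in THF at low temperature (addition–elimination on a β-sulfonyloxy acrylate, reaching adduct 8), and NaOMe in MeOH then closes the ring, returning to the route at 10.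

**Step 3.** Insertion may be slow because the phenol is chelated to the ester, so that carbene dimerization, insertion into adventitious water or addition to a benzyl ring takes over. Fallback: classical alkylation. From 3, SO2Cl2 in CH2Cl2 would give methyl 2-chloro-4,4-dimethoxy-3-oxobutanoate F2, which alkylates the cesium phenoxide of 2 (Cs2CO3, acetone) and returns to the route at 5.

**Step 4.** Competing C-methylation would give a quaternary keto ester that cannot enter step 5. Fallback: from 5, trimethyl orthoformate and catalytic p-TsOH in MeOH would give the dimethyl ketal methyl 2-[5-(benzyloxy)-2-(benzyloxycarbonyl)-3-methylphenoxy]-3,3,4,4-tetramethoxybutanoate F3. TMSOTf and i-Pr2NEt then eliminate methanol and return to the route at 6; C-alkylation is impossible on this path.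

**Step 10.** Formylation may occur at a5 instead of a3, since both are ortho to the a4 hydroxyl. The phenol is also deactivated by the para carbonyl, so conversion may be incomplete, and the methanol liberated may slowly open ring C. Fallback: the a3 carbon is introduced before the ether exists, where the regiochemistry is unambiguous.
- Phenol 2 has a single free position ortho to its hydroxyl, a3, so the same MgCl2/Et3N/paraformaldehyde conditions would give benzyl 4-(benzyloxy)-3-formyl-2-hydroxy-6-methylbenzoate F4.
- Ethylene glycol and p-TsOH (toluene, water removal) would give benzyl 4-(benzyloxy)-3-(1,3-dioxolan-2-yl)-2-hydroxy-6-methylbenzoate F5.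
- The operations of steps 3 to 9 would then lead in turn to the dioxolanyl aryloxy keto ester F6, the dioxolanyl enol ether F7, the dioxolanyl diaryl ether resorcinol F8, its hydroxymethyl derivative F9, the silyl ether F10, the hydroxy acid F11 and the 4-(1,3-dioxolan-2-yl) depsidone F12.
- The aqueous acid of step 11 then opens the dioxolane together with the other masks and returns to the route at 18.

This costs one additional step and makes the substrate of the ring-forming step more crowded, which is why it is held in reserve.

## Further compounds

F0 | step 12 | none | none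
F1 | step 5 | methyl 2-[5-(benzyloxy)-2-(benzyloxycarbonyl)-3-methylphenoxy]-4,4-dimethoxy-3-(trifluoromethylsulfonyloxy)but-2-enoate | COC(=O)C(Oc1cc(OCc2ccccc2)cc(C)c1C(=O)OCc1ccccc1)=C(OS(=O)(=O)C(F)(F)F)C(OC)OC
F2 | step 3 | methyl 2-chloro-4,4-dimethoxy-3-oxobutanoate | COC(=O)C(Cl)C(=O)C(OC)OC
F3 | step 4 | methyl 2-[5-(benzyloxy)-2-(benzyloxycarbonyl)-3-methylphenoxy]-3,3,4,4-tetramethoxybutanoate | COC(=O)C(Oc1cc(OCc2ccccc2)cc(C)c1C(=O)OCc1ccccc1)C(OC)(OC)C(OC)OC
F4 | step 10 | benzyl 4-(benzyloxy)-3-formyl-2-hydroxy-6-methylbenzoate | Cc1cc(OCc2ccccc2)c(C=O)c(O)c1C(=O)OCc1ccccc1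
F5 | step 10 | benzyl 4-(benzyloxy)-3-(1,3-dioxolan-2-yl)-2-hydroxy-6-methylbenzoate | Cc1cc(OCc2ccccc2)c(C2OCCO2)c(O)c1C(=O)OCc1ccccc1
F6 | step 10 | methyl 2-[5-(benzyloxy)-2-(benzyloxycarbonyl)-6-(1,3-dioxolan-2-yl)-3-methylphenoxy]-4,4-dimethoxy-3-oxobutanoate | COC(=O)C(Oc1c(C2OCCO2)c(OCc2ccccc2)cc(C)c1C(=O)OCc1ccccc1)C(=O)C(OC)OC
F7 | step 10 | methyl 2-[5-(benzyloxy)-2-(benzyloxycarbonyl)-6-(1,3-dioxolan-2-yl)-3-methylphenoxy]-3,4,4-trimethoxybut-2-enoate | COC(=O)C(Oc1c(C2OCCO2)c(OCc2ccccc2)cc(C)c1C(=O)OCc1ccccc1)=C(OC)C(OC)OC
F8 | step 10 | methyl 3-[5-(benzyloxy)-2-(benzyloxycarbonyl)-6-(1,3-dioxolan-2-yl)-3-methylphenoxy]-2-(dimethoxymethyl)-4,6-dihydroxybenzoate | COC(=O)c1c(O)cc(O)c(Oc2c(C3OCCO3)c(OCc3ccccc3)cc(C)c2C(=O)OCc2ccccc2)c1C(OC)OC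
F9 | step 10 | methyl 3-[5-(benzyloxy)-2-(benzyloxycarbonyl)-6-(1,3-dioxolan-2-yl)-3-methylphenoxy]-2-(dimethoxymethyl)-4,6-dihydroxy-5-(hydroxymethyl)benzoate | COC(=O)c1c(O)c(CO)c(O)c(Oc2c(C3OCCO3)c(OCc3ccccc3)cc(C)c2C(=O)OCc2ccccc2)c1C(OC)OC
F10 | step 10 | methyl 3-[5-(benzyloxy)-2-(benzyloxycarbonyl)-6-(1,3-dioxolan-2-yl)-3-methylphenoxy]-5-({[tert-butyl(dimethyl)silyl]oxy}methyl)-2-(dimethoxymethyl)-4,6-dihydroxybenzoate | COC(=O)c1c(O)c(CO[Si](C)(C)C(C)(C)C)c(O)c(Oc2c(C3OCCO3)c(OCc3ccccc3)cc(C)c2C(=O)OCc2ccccc2)c1C(OC)OC
F11 | step 10 | 2-[3-({[tert-butyl(dimethyl)silyl]oxy}methyl)-6-(dimethoxymethyl)-2,4-dihydroxy-5-(methoxycarbonyl)phenoxy]-3-(1,3-dioxolan-2-yl)-4-hydroxy-6-methylbenzoic acid | COC(=O)c1c(O)c(CO[Si](C)(C)C(C)(C)C)c(O)c(Oc2c(C3OCCO3)c(O)cc(C)c2C(=O)O)c1C(OC)OC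
F12 | step 10 | methyl 9-({[tert-butyl(dimethyl)silyl]oxy}methyl)-6-(dimethoxymethyl)-4-(1,3-dioxolan-2-yl)-3,8-dihydroxy-1-methyl-11-oxo-11H-dibenzo[b,e][1,4]dioxepine-7-carboxylate | Cc1cc(O)c(C3OCCO3)c2c1C(=O)Oc1c(CO[Si](C)(C)C(C)(C)C)c(O)c(C(=O)OC)c(C(OC)OC)c1O2
A1 | alternative 1 | isocoumarin-fused depsidone (methoxymethyl ethers at a4 and b3, silyl ether at the b2 side chain, formyl at a3) | Cc1cc(OCOC)c(C=O)c2c1C(=O)Oc1c(CO[Si](C)(C)C(C)(C)C)c(OCOC)c3c(c1O2)C=COC3=O
A2 | alternative 1 | protected salazinic acid lactol (target configuration drawn; equilibrating pair) | Cc1cc(OCOC)c(C=O)c2c1C(=O)Oc1c(CO[Si](C)(C)C(C)(C)C)c(OCOC)c3c(c1O2)[C@@H](O)OC3=O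
A3 | alternative 2 | triyne: ring B with a but-2-ynoate on the b1 oxygen and a 3-[(ethynyldimethylsilyl)oxy]prop-1-ynyl ether on the b6 oxygen | CC#CC(=O)Oc1c(CO[Si](C)(C)C(C)(C)C)c(OCOC)c(C(=O)OC)c(C(OC)OC)c1OC#CCO[Si](C)(C)C#C
A4 | alternative 2 | oxasilole-fused depsidone (silicon on a4, its oxygen on the a3 methylene) | Cc1cc2c(c3c1C(=O)Oc1c(CO[Si](C)(C)C(C)(C)C)c(OCOC)c(C(=O)OC)c(C(OC)OC)c1O3)CO[Si]2(C)C
A5 | alternative 3 | dehydroacetic acid (3-acetyl-4-hydroxy-6-methyl-2H-pyran-2-one) | CC(=O)C1=C(O)C=C(C)OC1=O
A6 | alternative 3 | 3-acetyl-6-methyl-4-(aryloxy)-2H-pyran-2-one, aryl being ring B bound through the b6 oxygen with free b1 hydroxyl | CC(=O)C1=C(Oc2c(O)c(CO[Si](C)(C)C(C)(C)C)c(OCOC)c(C(=O)OC)c2C(OC)OC)C=C(C)OC1=O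
A7 | alternative 3 | protected depsidone lacking the a3 formyl group | Cc1cc(O)cc2c1C(=O)Oc1c(CO[Si](C)(C)C(C)(C)C)c(OCOC)c(C(=O)OC)c(C(OC)OC)c1O2
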